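**Plan**

- Cuts: in the target lactone (O1, carbonyl C2, C3, C4, C5) the O1–C2 bond is opened to a γ-hydroxy tert-butyl ester, C5 is taken back to a nitromethyl group, and C3–CH2(syringyl) and C3–C4 are then cut together.
- Enabling feature: C3 of the lactone ring carries the hydroxyl, the carbonyl carbon C2 and two carbon arms (the syringyl CH2 and C4). It therefore maps onto the ketone carbon of a silyl glyoxylate, which first accepts a benzyl nucleophile and then, after a C-to-O silyl shift, reacts as an enolate at the same carbon.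
- Forward: silyl glyoxylate, benzylic Grignard reagent and nitroalkene are joined in one flask into the open chain (C3–benzyl bond first, then C3–C4). CH2NO2 is then turned into CO2H and reduced to CH2OH, and the only ring, the γ-lactone, closes last by attack of O1 on C2, before desilylation and debenzylation.
- Stereochemistry: the C3/C4 relationship comes from the Z magnesium enolate meeting the E nitroalkene in a closed transition state. The coupling is run racemic, and the 3S,4S series is selected at the acid stage by separating N-acyl derivatives of (S)-4-benzyl-1,3-thiazolidine-2-thione, which is then removed by reduction.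

Key step: step 10

Assumption: the Brook rearrangement is taken to give the Z chloromagnesium enolate (OMgCl and OSi cis), as chelation in the alkoxide suggests. No reliable chiral controller is available for this enolate, so the coupling product, its magnesium precursors and the derived acid are racemates, named and drawn as the enantiomer that is carried on.

**Route**

Step 1
Reactants: 1 tert-butyl diazoacetate
Product: 2 tert-butyl 2-(tert-butyldimethylsilyl)-2-diazoacetate
Conditions: TBSOTf, iPr2NEt, Et2O, −30 °C to rt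
Reagents that add atoms: tert-butyldimethylsilyl trifluoromethanesulfonate, CC(C)(C)[Si](C)(C)OS(=O)(=O)C(F)(F)F
Why: The nucleophilic diazo carbon attacks the silyl triflate and the amine removes the proton of the resulting diazonium ion (C-silylation of a diazoacetate).

Step 2
Reactants: 2 tert-butyl 2-(tert-butyldimethylsilyl)-2-diazoacetate
Product: 3 tert-butyl 2-(tert-butyldimethylsilyl)-2-oxoacetate
Conditions: Oxone (2KHSO5·KHSO4·K2SO4), NaHCO3, acetone/H2O/CH2Cl2, 0 °C to rt
Reagents that add atoms: potassium peroxymonosulfate (active part of Oxone), [K+].[O-]S(=O)(=O)OO; the oxygen is passed on through dimethyldioxirane, CC1(C)OO1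
Why: Dimethyldioxirane formed in the flask transfers an oxygen atom to the diazo carbon with loss of N2 (oxidation of an α-silyl diazo ester to the acylsilane), the standard access to silyl glyoxylates.

Step 3
Reactants: 4 syringaldehyde
Product: 5 4-(benzyloxy)-3,5-dimethoxybenzaldehyde
Conditions: BnBr, K2CO3, DMF, rt
Reagents that add atoms: benzyl bromide, BrCc1ccccc1
Why: Williamson etherification of the phenoxide; the benzyl ether masks the acidic phenol through the organomagnesium chemistry and falls off at the end by hydrogenolysis.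

Step 4
Reactants: 5 4-(benzyloxy)-3,5-dimethoxybenzaldehyde
Product: 6 [4-(benzyloxy)-3,5-dimethoxyphenyl]methanol
Conditions: NaBH4, MeOH/THF, 0 °C
Reagents that add atoms: none
Why: Borohydride reduction of an aromatic aldehyde to the benzylic alcohol.

Step 5
Reactants: 6 [4-(benzyloxy)-3,5-dimethoxyphenyl]methanol
Product: 7 2-(benzyloxy)-5-(chloromethyl)-1,3-dimethoxybenzene
Conditions: SOCl2, CH2Cl2, 0 °C
Reagents that add atoms: thionyl chloride, O=S(Cl)Cl
Why: Chlorodehydroxylation through the chlorosulfite, fast for an electron-rich benzylic alcohol at 0 °C, where the aryl benzyl ether is stable to the HCl formed.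

Step 6
Reactants: 7 2-(benzyloxy)-5-(chloromethyl)-1,3-dimethoxybenzene
Product: 8 [4-(benzyloxy)-3,5-dimethoxybenzyl]magnesium chloride
Conditions: Mg turnings (I2-activated, excess), 2-MeTHF, 0 °C, slow addition; titrated solution used directly
Reagents that add atoms: magnesium, [Mg]
Why: Oxidative insertion of magnesium into the benzylic C–Cl bond (Grignard formation); excess metal, high dilution, low temperature and 2-methyltetrahydrofuran hold back Wurtz coupling.

Step 7
Reactants: 9 2-(3,4-dimethoxyphenyl)ethanol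
Product: 10 2-(3,4-dimethoxyphenyl)acetaldehyde
Conditions: Dess–Martin periodinane, CH2Cl2, 0 °C to rt; used crude
Reagents that add atoms: none
Why: Dess–Martin oxidation stops at the aldehyde under near-neutral conditions, which suits an enolisable arylacetaldehyde that is taken on without storage.

Step 8
Reactants: 10 2-(3,4-dimethoxyphenyl)acetaldehyde; 11 nitromethane
Product: 12 rac-1-(3,4-dimethoxyphenyl)-3-nitropropan-2-ol
Conditions: MeNO2 (5 equiv), KOtBu (10 mol%), THF/t-BuOH, 0 °C
Reagents that add atoms: none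
Why: Henry (nitroaldol) addition of the nitronate to the aldehyde with catalytic base at 0 °C to limit aldehyde self-condensation; the carbinol centre forms racemic and is destroyed in step 9.

Step 9
Reactants: 12 rac-1-(3,4-dimethoxyphenyl)-3-nitropropan-2-ol
Product: 14 (E)-1,2-dimethoxy-4-(3-nitroprop-2-en-1-yl)benzene, via mesylate 13 (not isolated)
Conditions: MsCl, iPr2NEt (2.2 equiv), CH2Cl2, −40 to −10 °C; rapid cold work-up
Reagents that add atoms: none
Why: Mesylation followed by E1cB elimination through the nitronate gives the E nitroalkene (dehydration of a nitroaldol); the small excess of base, low temperature and short contact time are chosen to prevent base-mediated drift of the double bond into conjugation with the arene.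

Step 10
Reactants: 3 tert-butyl 2-(tert-butyldimethylsilyl)-2-oxoacetate; 8 [4-(benzyloxy)-3,5-dimethoxybenzyl]magnesium chloride; 14 (E)-1,2-dimethoxy-4-(3-nitroprop-2-en-1-yl)benzene
Product: 18 rac-tert-butyl (2S,3S)-2-[4-(benzyloxy)-3,5-dimethoxybenzyl]-2-[(tert-butyldimethylsilyl)oxy]-3-(3,4-dimethoxybenzyl)-4-nitrobutanoate, via chloromagnesium alkoxide 15 (not isolated), via Z chloromagnesium enolate 16 (not isolated), via chloromagnesium nitronate 17 (not isolated)
Conditions: 8 (1.3 equiv) added dropwise to 3 (1.3 equiv) and 14 (1.0 equiv), THF, −78 °C; then AcOH, −78 °C to rt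
Reagents that add atoms: none
Why: The Grignard reagent 8 adds to the acylsilane carbonyl of 3 to give alkoxide 15, a C-to-O 1,2-silyl shift (Brook rearrangement), driven by conjugation of the carbanion with the ester, turns 15 into the Z glycolate enolate 16 with the C2 oxygen already silylated, and 16 adds in Michael fashion to nitroalkene 14 to give nitronate 17, which acetic acid protonates to 18. The closest known reaction type is the three-component coupling of silyl glyoxylates with Grignard reagents and nitroalkenes or aldehydes. No ring is closed. The new stereocentres C2 and C3 are set together: with OMgCl and OSi cis on the enolate, a closed magnesium-bridged synclinal transition state that holds the nitro group over the enolate oxygen and the veratrylmethyl group anti to the enolate C=C joins the Si face of the enolate carbon to the Si face of the nitroalkene β-carbon (like topicity, Re/Re in the mirror image), which is the 2S,3S/2R,3R pair the target needs. No chiral controller is present, so 18 should form as a racemate and the 2S,3S series is selected in step 12. The step needs attack of 8 on the silyl ketone ahead of the ester and the nitroalkene, and C–C bond formation by 16 ahead of proton abstraction from the benzylic allylic CH2 of 14 or attack on a second molecule of 3; the high electrophilicity of the acylsilane carbonyl, the bulk of the tert-butyl ester, the nitroalkene being present from the start, slow addition and −78 °C are meant to secure this.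

Step 11
Reactants: 18 rac-tert-butyl (2S,3S)-2-[4-(benzyloxy)-3,5-dimethoxybenzyl]-2-[(tert-butyldimethylsilyl)oxy]-3-(3,4-dimethoxybenzyl)-4-nitrobutanoate
Product: 19 rac-(2R,3S)-3-[4-(benzyloxy)-3,5-dimethoxybenzyl]-4-tert-butoxy-3-[(tert-butyldimethylsilyl)oxy]-2-(3,4-dimethoxybenzyl)-4-oxobutanoic acid
Conditions: NaNO2 (3 equiv), AcOH (10 equiv), DMSO, 35 °C
Reagents that add atoms: sodium nitrite, [Na+].[O-]N=O; water, O
Why: Nitrosation of the primary nitronate gives a nitrolic acid that loses nitrous acid to a nitrile oxide and is hydrolysed through the hydroxamic acid to the carboxylic acid (nitrosative, Nef-type conversion of a primary nitroalkane to the acid); the weakly acidic medium spares the silyl ether and tert-butyl ester, and no aldehyde intervenes, so the adjacent C–H stereocentre is not at risk (the descriptor changes to 2R only through CIP priorities).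

Step 12
Reactants: 19 rac-(2R,3S)-3-[4-(benzyloxy)-3,5-dimethoxybenzyl]-4-tert-butoxy-3-[(tert-butyldimethylsilyl)oxy]-2-(3,4-dimethoxybenzyl)-4-oxobutanoic acid; 20 (S)-4-benzyl-1,3-thiazolidine-2-thione
Product: 21 tert-butyl (2S,3R)-4-[(4S)-4-benzyl-2-thioxo-1,3-thiazolidin-3-yl]-2-[4-(benzyloxy)-3,5-dimethoxybenzyl]-2-[(tert-butyldimethylsilyl)oxy]-3-(3,4-dimethoxybenzyl)-4-oxobutanoate
Conditions: DCC, DMAP (cat.), CH2Cl2, 0 °C to rt; separation of the two diastereomers on silica gel
Reagents that add atoms: none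
Why: Steglich-type N-acylation of the thiazolidinethione turns the two enantiomers of 19 into two diastereomeric, yellow N-acyl derivatives that should separate by chromatography, so this step selects the absolute configuration at both centres; the isomers would be assigned by X-ray analysis against the known auxiliary centre.

Step 13
Reactants: 21 tert-butyl (2S,3R)-4-[(4S)-4-benzyl-2-thioxo-1,3-thiazolidin-3-yl]-2-[4-(benzyloxy)-3,5-dimethoxybenzyl]-2-[(tert-butyldimethylsilyl)oxy]-3-(3,4-dimethoxybenzyl)-4-oxobutanoate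
Product: 23 tert-butyl (2S,3S)-2-[4-(benzyloxy)-3,5-dimethoxybenzyl]-2-[(tert-butyldimethylsilyl)oxy]-3-(3,4-dimethoxybenzyl)-4-hydroxybutanoate, via aldehyde 22 (not isolated)
Conditions: NaBH4, THF/EtOH, 0 °C
Reagents that add atoms: none
Why: Hydride attacks the activated thioimide carbonyl, the thiazolidinethione is expelled to give aldehyde 22, and excess borohydride reduces this at once to the primary alcohol (reductive cleavage of an N-acyl thiazolidinethione), faster than it can enolise at C3; the hindered tert-butyl ester is left alone.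

Step 14
Reactants: 23 tert-butyl (2S,3S)-2-[4-(benzyloxy)-3,5-dimethoxybenzyl]-2-[(tert-butyldimethylsilyl)oxy]-3-(3,4-dimethoxybenzyl)-4-hydroxybutanoate
Product: 25 (3S,4S)-3-[4-(benzyloxy)-3,5-dimethoxybenzyl]-4-(3,4-dimethoxybenzyl)-3-hydroxyoxolan-2-one, via silyloxy lactone 24 (not isolated)
Conditions: TFA/CH2Cl2 (1:3), H2O (5 equiv), 0 °C to rt; evaporation with toluene; then TBAF, AcOH, THF, rt
Reagents that add atoms: none
Why: TFA promotes acyl substitution at the tert-butyl ester by the γ-hydroxyl (5-exo-trig lactonisation, the tert-butyl group leaving as tert-butanol with water as cation trap), and fluoride then cleaves the hindered tertiary silyl ether through Si–F bond formation while acetic acid keeps the medium from opening the lactone; neither stage touches C3 or C4.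

Step 15
Reactants: 25 (3S,4S)-3-[4-(benzyloxy)-3,5-dimethoxybenzyl]-4-(3,4-dimethoxybenzyl)-3-hydroxyoxolan-2-one
Product: 26 (3S,4S)-4-(3,4-dimethoxybenzyl)-3-hydroxy-3-(4-hydroxy-3,5-dimethoxybenzyl)oxolan-2-one
Conditions: H2 (1 atm), 10% Pd/C, EtOAc/EtOH, rt
Reagents that add atoms: none
Why: Hydrogenolysis of the aryl benzyl ether; the molecule has no other benzylic C–O bond, and the lactone and tertiary alcohol are inert.

**Compound list**

1 | tert-butyl diazoacetate | CC(C)(C)OC(=O)C=[N+]=[N-] | starting material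
2 | tert-butyl 2-(tert-butyldimethylsilyl)-2-diazoacetate | CC(C)(C)OC(=O)C(=[N+]=[N-])[Si](C)(C)C(C)(C)C | intermediate
3 | tert-butyl 2-(tert-butyldimethylsilyl)-2-oxoacetate | CC(C)(C)OC(=O)C(=O)[Si](C)(C)C(C)(C)C | intermediate
4 | syringaldehyde (4-hydroxy-3,5-dimethoxybenzaldehyde) | COc1cc(C=O)cc(OC)c1O | starting material
5 | 4-(benzyloxy)-3,5-dimethoxybenzaldehyde | COc1cc(C=O)cc(OC)c1OCc1ccccc1 | intermediate
6 | [4-(benzyloxy)-3,5-dimethoxyphenyl]methanol | COc1cc(CO)cc(OC)c1OCc1ccccc1 | intermediate
7 | 2-(benzyloxy)-5-(chloromethyl)-1,3-dimethoxybenzene | COc1cc(CCl)cc(OC)c1OCc1ccccc1 | intermediate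
8 | [4-(benzyloxy)-3,5-dimethoxybenzyl]magnesium chloride | COc1cc(C[Mg]Cl)cc(OC)c1OCc1ccccc1 | intermediate
9 | 2-(3,4-dimethoxyphenyl)ethanol | COc1ccc(CCO)cc1OC | starting material
10 | 2-(3,4-dimethoxyphenyl)acetaldehyde | COc1ccc(CC=O)cc1OC | intermediate
11 | nitromethane | C[N+](=O)[O-] | starting material
12 | rac-1-(3,4-dimethoxyphenyl)-3-nitropropan-2-ol | COc1ccc(CC(O)C[N+](=O)[O-])cc1OC | intermediate
13 | rac-1-(3,4-dimethoxyphenyl)-3-nitropropan-2-yl methanesulfonate | COc1ccc(CC(OS(C)(=O)=O)C[N+](=O)[O-])cc1OC | intermediate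
14 | (E)-1,2-dimethoxy-4-(3-nitroprop-2-en-1-yl)benzene | COc1ccc(C/C=C/[N+](=O)[O-])cc1OC | intermediate
15 | rac-tert-butyl 3-[4-(benzyloxy)-3,5-dimethoxyphenyl]-2-(tert-butyldimethylsilyl)-2-[(chloromagnesio)oxy]propanoate | CC(C)(C)OC(=O)C(O[Mg]Cl)(Cc1cc(OC)c(OCc2ccccc2)c(OC)c1)[Si](C)(C)C(C)(C)C | intermediate
16 | chloromagnesium (Z)-3-[4-(benzyloxy)-3,5-dimethoxyphenyl]-1-tert-butoxy-2-[(tert-butyldimethylsilyl)oxy]prop-1-en-1-olate | CC(C)(C)O/C(O[Mg]Cl)=C(/O[Si](C)(C)C(C)(C)C)Cc1cc(OC)c(OCc2ccccc2)c(OC)c1 | intermediate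
17 | chloromagnesium nitronate of 18 (racemate, one enantiomer drawn) | CC(C)(C)OC(=O)[C@](O[Si](C)(C)C(C)(C)C)(Cc1cc(OC)c(OCc2ccccc2)c(OC)c1)[C@@H](Cc1ccc(OC)c(OC)c1)C=[N+]([O-])O[Mg]Cl | intermediate
18 | rac-tert-butyl (2S,3S)-2-[4-(benzyloxy)-3,5-dimethoxybenzyl]-2-[(tert-butyldimethylsilyl)oxy]-3-(3,4-dimethoxybenzyl)-4-nitrobutanoate (one enantiomer drawn) | CC(C)(C)OC(=O)[C@](O[Si](C)(C)C(C)(C)C)(Cc1cc(OC)c(OCc2ccccc2)c(OC)c1)[C@@H](Cc1ccc(OC)c(OC)c1)C[N+](=O)[O-] | intermediate
19 | rac-(2R,3S)-3-[4-(benzyloxy)-3,5-dimethoxybenzyl]-4-tert-butoxy-3-[(tert-butyldimethylsilyl)oxy]-2-(3,4-dimethoxybenzyl)-4-oxobutanoic acid (one enantiomer drawn) | CC(C)(C)OC(=O)[C@](O[Si](C)(C)C(C)(C)C)(Cc1cc(OC)c(OCc2ccccc2)c(OC)c1)[C@@H](Cc1ccc(OC)c(OC)c1)C(=O)O | intermediate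
20 | (S)-4-benzyl-1,3-thiazolidine-2-thione | S=C1N[C@@H](Cc2ccccc2)CS1 | starting material
21 | tert-butyl (2S,3R)-4-[(4S)-4-benzyl-2-thioxo-1,3-thiazolidin-3-yl]-2-[4-(benzyloxy)-3,5-dimethoxybenzyl]-2-[(tert-butyldimethylsilyl)oxy]-3-(3,4-dimethoxybenzyl)-4-oxobutanoate | CC(C)(C)OC(=O)[C@](O[Si](C)(C)C(C)(C)C)(Cc1cc(OC)c(OCc2ccccc2)c(OC)c1)[C@@H](Cc1ccc(OC)c(OC)c1)C(=O)N1C(=S)SC[C@@H]1Cc1ccccc1 | intermediate
22 | tert-butyl (2S,3R)-2-[4-(benzyloxy)-3,5-dimethoxybenzyl]-2-[(tert-butyldimethylsilyl)oxy]-3-(3,4-dimethoxybenzyl)-4-oxobutanoate | CC(C)(C)OC(=O)[C@](O[Si](C)(C)C(C)(C)C)(Cc1cc(OC)c(OCc2ccccc2)c(OC)c1)[C@@H](Cc1ccc(OC)c(OC)c1)C=O | intermediate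
23 | tert-butyl (2S,3S)-2-[4-(benzyloxy)-3,5-dimethoxybenzyl]-2-[(tert-butyldimethylsilyl)oxy]-3-(3,4-dimethoxybenzyl)-4-hydroxybutanoate | CC(C)(C)OC(=O)[C@](O[Si](C)(C)C(C)(C)C)(Cc1cc(OC)c(OCc2ccccc2)c(OC)c1)[C@@H](Cc1ccc(OC)c(OC)c1)CO | intermediate
24 | (3S,4S)-3-[4-(benzyloxy)-3,5-dimethoxybenzyl]-3-[(tert-butyldimethylsilyl)oxy]-4-(3,4-dimethoxybenzyl)oxolan-2-one | COc1ccc(C[C@H]2COC(=O)[C@]2(O[Si](C)(C)C(C)(C)C)Cc2cc(OC)c(OCc3ccccc3)c(OC)c2)cc1OC | intermediate
25 | (3S,4S)-3-[4-(benzyloxy)-3,5-dimethoxybenzyl]-4-(3,4-dimethoxybenzyl)-3-hydroxyoxolan-2-one | COc1ccc(C[C@H]2COC(=O)[C@]2(O)Cc2cc(OC)c(OCc3ccccc3)c(OC)c2)cc1OC | intermediate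
26 | (3S,4S)-4-(3,4-dimethoxybenzyl)-3-hydroxy-3-(4-hydroxy-3,5-dimethoxybenzyl)oxolan-2-one | COc1ccc(C[C@H]2COC(=O)[C@]2(O)Cc2cc(OC)c(O)c(OC)c2)cc1OC | target

**Step count and risks**

Total: 15 steps. Longest linear sequence: 10 steps, from syringaldehyde 4 to 26 (steps 3, 4, 5, 6, 10, 11, 12, 13, 14, 15).

Most likely to fail, in order:

1. Step 10. The basic enolate or the Grignard reagent may abstract a proton from the benzylic allylic CH2 of the nitroalkene instead of forming the C–C bond. The Grignard reagent may also add directly to the nitroalkene, the enolate may attack a second silyl glyoxylate, or the simple diastereoselection may be weak. The fallback sets out from 3 and 8 and comes back at 18, with the enolate chemistry moved to Lewis acidic conditions where no base meets the nitroalkene. Reagent 8 would be added to 3 alone at −78 °C and the enolate quenched with acetic acid to give rac-tert-butyl 3-[4-(benzyloxy)-3,5-dimethoxyphenyl]-2-[(tert-butyldimethylsilyl)oxy]propanoate F1. Treatment with LiN(iPr)2 and Me3SiCl in THF at −78 °C should give the tert-butyl trimethylsilyl ketene acetal F2. A Mukaiyama–Michael addition of this acetal to nitroalkene 14, promoted by TiCl2(OiPr)2 in CH2Cl2 at −78 °C and followed by aqueous hydrolysis of the silyl nitronate, should return 18. If the open transition state gives both diastereomers, they would be separated at this point.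

2. Step 12. N-Acylation at the hindered carboxyl group may be slow, with rearrangement of the activated ester to the N-acylurea, and the two diastereomers may not separate well on silica. The fallback sets out from 19 and comes back at 23, resolving after the reduction instead of before it. BH3·SMe2 in THF at 0 °C should reduce the acid selectively to rac-tert-butyl (2S,3S)-2-[4-(benzyloxy)-3,5-dimethoxybenzyl]-2-[(tert-butyldimethylsilyl)oxy]-3-(3,4-dimethoxybenzyl)-4-hydroxybutanoate F4. Acylation of the unhindered primary alcohol with (1S)-camphanic chloride, pyridine and catalytic DMAP would give the (2S,3S)-configured camphanate F5 together with the diastereomeric camphanate of the (2R,3R)-alcohol F6, which would be removed by chromatography or crystallisation. Methanolysis of the camphanate with K2CO3 in MeOH at 0 °C should then release 23.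

3. Step 11. Nitrosation of the hindered nitronate may stall, or the nitrosating medium may attack the electron-rich arenes. The fallback sets out from 18 and comes back at 19, replacing the nitrosative route by a reductive Nef reaction and a separate oxidation. The nitronate would be formed with NaOMe in MeOH and added to aqueous TiCl3 buffered with NH4OAc to give rac-tert-butyl (2S,3R)-2-[4-(benzyloxy)-3,5-dimethoxybenzyl]-2-[(tert-butyldimethylsilyl)oxy]-3-(3,4-dimethoxybenzyl)-4-oxobutanoate F3. This aldehyde can epimerise next to the carbonyl, so it would be oxidised at once under Pinnick conditions (NaClO2, NaH2PO4, 2-methyl-2-butene, t-BuOH/H2O) to 19.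

**Further compounds**

F1 | step 10 | rac-tert-butyl 3-[4-(benzyloxy)-3,5-dimethoxyphenyl]-2-[(tert-butyldimethylsilyl)oxy]propanoate | CC(C)(C)OC(=O)C(O[Si](C)(C)C(C)(C)C)Cc1cc(OC)c(OCc2ccccc2)c(OC)c1
F2 | step 10 | {[3-[4-(benzyloxy)-3,5-dimethoxyphenyl]-1-tert-butoxy-2-[(tert-butyldimethylsilyl)oxy]prop-1-en-1-yl]oxy}trimethylsilane (E/Z mixture) | CC(C)(C)OC(O[Si](C)(C)C)=C(O[Si](C)(C)C(C)(C)C)Cc1cc(OC)c(OCc2ccccc2)c(OC)c1
F3 | step 11 | rac-tert-butyl (2S,3R)-2-[4-(benzyloxy)-3,5-dimethoxybenzyl]-2-[(tert-butyldimethylsilyl)oxy]-3-(3,4-dimethoxybenzyl)-4-oxobutanoate (one enantiomer drawn) | CC(C)(C)OC(=O)[C@](O[Si](C)(C)C(C)(C)C)(Cc1cc(OC)c(OCc2ccccc2)c(OC)c1)[C@@H](Cc1ccc(OC)c(OC)c1)C=O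
F4 | step 12 | rac-tert-butyl (2S,3S)-2-[4-(benzyloxy)-3,5-dimethoxybenzyl]-2-[(tert-butyldimethylsilyl)oxy]-3-(3,4-dimethoxybenzyl)-4-hydroxybutanoate (one enantiomer drawn) | CC(C)(C)OC(=O)[C@](O[Si](C)(C)C(C)(C)C)(Cc1cc(OC)c(OCc2ccccc2)c(OC)c1)[C@@H](Cc1ccc(OC)c(OC)c1)CO
F5 | step 12 | (2S,3S)-3-[4-(benzyloxy)-3,5-dimethoxybenzyl]-4-tert-butoxy-3-[(tert-butyldimethylsilyl)oxy]-2-(3,4-dimethoxybenzyl)-4-oxobutyl (1S,4R)-4,7,7-trimethyl-3-oxo-2-oxabicyclo[2.2.1]heptane-1-carboxylate | CC(C)(C)OC(=O)[C@](O[Si](C)(C)C(C)(C)C)(Cc1cc(OC)c(OCc2ccccc2)c(OC)c1)[C@@H](Cc1ccc(OC)c(OC)c1)COC(=O)[C@]1(OC2=O)CC[C@]2(C)C1(C)C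
F6 | step 12 | (2R,3R)-3-[4-(benzyloxy)-3,5-dimethoxybenzyl]-4-tert-butoxy-3-[(tert-butyldimethylsilyl)oxy]-2-(3,4-dimethoxybenzyl)-4-oxobutyl (1S,4R)-4,7,7-trimethyl-3-oxo-2-oxabicyclo[2.2.1]heptane-1-carboxylate | CC(C)(C)OC(=O)[C@@](O[Si](C)(C)C(C)(C)C)(Cc1cc(OC)c(OCc2ccccc2)c(OC)c1)[C@H](Cc1ccc(OC)c(OC)c1)COC(=O)[C@]1(OC2=O)CC[C@]2(C)C1(C)C
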